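**Retrosynthetic overview**
1. The pyran lactol is closed last through its C–O bond: acid frees the ring hydroxyl and a side-chain aldehyde of 24, which cyclise to 25.
2. The tertiary carbinol of the cyclohexane comes from equatorial methyl addition to ketone 23; the ethylene bridge comes from a decarboxylative Giese union of hydroazulenyl acetic acid 12 with α-methylene ketone 22.
3. Enone 22 comes from (S)-4-silyloxy-3-methylcyclohexenone 18 by anti conjugate addition and methylenation; its single controlling C–O stereocentre is set by a new asymmetric γ-hydroxylation of a dienol ether.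
4. Acid 12: side chain by Johnson–Claisen chirality transfer; cyclopentanol by SmI2 ketyl–enone closure onto a cycloheptadienone made by asymmetric conjugate addition to a cyclohexadienone and one-carbon ring expansion.
5. Ring order: seven-membered ring, then cyclopentanol (left half); the cyclohexane is present from the start and the pyran lactol is formed last (right half).

Assumption: compounds 1 and 13 and both Grignard solutions are bought; the lactol is described as the drawn equatorial (2S) anomer, which equilibrates with its C2 epimer in solution.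

**Step 1**
Reactants: 1 2,4,4-trimethylcyclohex-2-en-1-one
Product: 2 2,4,4-trimethylcyclohexa-2,5-dien-1-one
Conditions: DDQ (1.5 equiv), dioxane, 100 °C
Reagents that add atoms: none
Why: Quinone dehydrogenation of a 4,4-disubstituted cyclohexenone gives the cross-conjugated dienone because the quaternary C4 blocks aromatisation; no stereocentre is formed.

**Step 2**
Reactants: 2 2,4,4-trimethylcyclohexa-2,5-dien-1-one
Product: 4 {[(3S)-3-(but-3-en-1-yl)-4,4,6-trimethylcyclohexa-1,5-dien-1-yl]oxy}trimethylsilane, via bromomagnesium dienolate 3 (not isolated)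
Conditions: but-3-en-1-ylMgBr (1.3 equiv), CuBr·SMe2 (5 mol %), 1-[2-(diphenylphosphino)ferrocenyl]ethyldicyclohexylphosphine (Josiphos, 6 mol %, used as whichever enantiomer delivers 4), t-BuOMe, −75 °C; then Me3SiCl, Et3N, HMPA, −75 → 0 °C
Reagents that add atoms: but-3-en-1-ylmagnesium bromide, C=CCC[Mg]Br; chlorotrimethylsilane, C[Si](C)(C)Cl
Why: Copper-catalysed asymmetric conjugate addition of a Grignard reagent: the α-methyl group deactivates the other enone so the alkyl group adds only at C5, the chiral diphosphine–copper complex selects the enone face and sets this centre as S, and O-silylation fixes the enolate regiochemistry for the ring expansion.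

**Step 3**
Reactants: 4 {[(3S)-3-(but-3-en-1-yl)-4,4,6-trimethylcyclohexa-1,5-dien-1-yl]oxy}trimethylsilane
Product: 7 (5S)-5-(but-3-en-1-yl)-2,4,4-trimethylcyclohepta-2,6-dien-1-one, via silyloxycyclopropane 5 (not isolated), via chloro ketone 6 (not isolated)
Conditions: Et2Zn (1.3 equiv), CH2I2 (1.3 equiv), CH2Cl2, 0 °C; solvent exchange, FeCl3 (2.2 equiv), DMF, 0 → 23 °C; then NaOAc, MeOH, 65 °C
Reagents that add atoms: diiodomethane, ICI
Why: Furukawa cyclopropanation of the electron-rich silyl enol ether double bond, then Saegusa–Ito oxidative opening of the internal cyclopropane bond by FeCl3 and loss of HCl, inserts one carbon next to the carbonyl and gives the cross-conjugated cycloheptadienone without touching the stereocentre.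

**Step 4**
Reactants: 7 (5S)-5-(but-3-en-1-yl)-2,4,4-trimethylcyclohepta-2,6-dien-1-one
Product: 8 (5S)-2,4,4-trimethyl-5-(3-oxobutyl)cyclohepta-2,6-dien-1-one
Conditions: PdCl2 (10 mol %), CuCl (1 equiv), O2 (1 atm), DMF/H2O 7:1, 23 °C
Reagents that add atoms: water, O
Why: Tsuji–Wacker oxidation converts the terminal alkene to the methyl ketone by Markovnikov hydroxypalladation while the conjugated ring alkenes stay inert.

**Step 5**
Reactants: 8 (5S)-2,4,4-trimethyl-5-(3-oxobutyl)cyclohepta-2,6-dien-1-one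
Product: 9 (1S,3aS,8aS)-1-hydroxy-1,4,4,6-tetramethyl-2,3,3a,4,8,8a-hexahydroazulen-7(1H)-one
Conditions: SmI2 (2.2 equiv), HMPA (8 equiv), t-BuOH (2 equiv), THF, −78 °C
Reagents that add atoms: none
Why: SmI2 reductive ketyl–enone cyclisation (5-exo): the tether forces the new C–C bond onto its own face, which gives the cis ring fusion, and the bulky samarium-bound oxygen stays anti to the ring CH2 so the hydroxyl ends up syn to both ring-fusion hydrogens, the residual dienolate being protonated to the α-methyl enone.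

**Step 6**
Reactants: 9 (1S,3aS,8aS)-1-hydroxy-1,4,4,6-tetramethyl-2,3,3a,4,8,8a-hexahydroazulen-7(1H)-one
Product: 10 (1S,3aS,7R,8aS)-1,4,4,6-tetramethyl-1,2,3,3a,4,7,8,8a-octahydroazulene-1,7-diol
Conditions: (S)-2-methyl-CBS-oxazaborolidine (20 mol %), catecholborane (2.5 equiv), toluene, −78 °C
Reagents that add atoms: none
Why: Corey–Bakshi–Shibata reduction: the (S)-oxazaborolidine delivers hydride to the convex face (matched with the cis-fused skeleton) and sets the allylic carbinol as 7R, the configuration that is relayed to C5 in the next step.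

**Step 7**
Reactants: 10 (1S,3aS,7R,8aS)-1,4,4,6-tetramethyl-1,2,3,3a,4,7,8,8a-octahydroazulene-1,7-diol
Product: 12 2-[(1S,3aS,5R,8aS)-1-hydroxy-1,4,4,6-tetramethyl-1,2,3,3a,4,5,8,8a-octahydroazulen-5-yl]acetic acid, via ethyl ester 11 (not isolated)
Conditions: MeC(OEt)3 (8 equiv), EtCO2H (10 mol %), xylene, 140 °C; concentrate; LiOH, THF/MeOH/H2O, 40 °C; 1 M HCl work-up
Reagents that add atoms: triethyl orthoacetate, CC(OCC)(OCC)OCC; lithium hydroxide, [Li+].[OH-]
Why: Johnson–Claisen rearrangement: the ketene acetal formed on the 7R oxygen transfers the two-carbon chain suprafacially to C5 (1,3-chirality transfer, sets 5R beside the gem-dimethyl carbon) and moves the double bond to its final trisubstituted position, and the crude ester is saponified.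

**Step 8**
Reactants: 13 3-methylcyclohex-2-en-1-one
Product: 15 tert-butyldimethyl[(3-methylcyclohexa-1,3-dien-1-yl)oxy]silane, via bromomagnesium dienolate 14 (not isolated)
Conditions: MeMgBr (1.1 equiv), FeCl3 (5 mol %), Et2O, −20 °C; then t-BuMe2SiOTf (1.1 equiv), −20 → 0 °C
Reagents that add atoms: tert-butyldimethylsilyl trifluoromethanesulfonate, CC(C)(C)[Si](C)(C)OS(=O)(=O)C(F)(F)F
Why: Thermodynamic γ-deprotonation with the iron-catalysed Grignard base gives the endocyclic through-conjugated dienolate, which is O-silylated; no stereocentre is formed.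

**Step 9**
Reactants: 15 tert-butyldimethyl[(3-methylcyclohexa-1,3-dien-1-yl)oxy]silane
Product: 17 (4S)-4-hydroxy-3-methylcyclohex-2-en-1-one, via silyloxy vinyl epoxide 16 (not isolated)
Conditions: L-fructose-derived Shi ketone (30 mol %), Oxone (2KHSO5·KHSO4·K2SO4, 1.4 equiv KHSO5), K2CO3, Bu4NHSO4 (5 mol %), MeCN/dimethoxymethane/aq. Na2B4O7–Na2EDTA buffer (pH 10.5), 0 °C; then aq. citric acid, 23 °C
Reagents that add atoms: potassium peroxymonosulfate (active part of Oxone), [K+].[O-]S(=O)(=O)OO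
Why: Proposed new method: catalytic asymmetric vinylogous Rubottom oxidation, in which the chiral dioxirane from the fructose-derived ketone should epoxidise the distal C3=C4 bond of the 1-silyloxy diene (largest HOMO coefficient at C4, the site attacked by peracids in dienol ethers) through a spiro transition state that differentiates the faces of this trisubstituted ring alkene and sets C4 as S (the D-series ketone is used if the sense proves opposite), after which the silyloxy vinyl epoxide opens via the oxocarbenium ion and is hydrolysed to the γ-hydroxy enone; the closest known reactions are the chiral-ketone-catalysed epoxidation of silyl enol ethers and enol esters to α-hydroxy ketones and the racemic peracid vinylogous Rubottom oxidation of dienol ethers.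

**Step 10**
Reactants: 17 (4S)-4-hydroxy-3-methylcyclohex-2-en-1-one
Product: 18 (4S)-4-[(tert-butyldimethylsilyl)oxy]-3-methylcyclohex-2-en-1-one
Conditions: t-BuMe2SiCl (1.2 equiv), imidazole (2 equiv), DMF, 23 °C
Reagents that add atoms: tert-butyldimethylsilyl chloride, CC(C)(C)[Si](C)(C)Cl
Why: Standard silylation of the secondary alcohol; the bulky silyl ether then directs the conjugate addition to the opposite face.

**Step 11**
Reactants: 18 (4S)-4-[(tert-butyldimethylsilyl)oxy]-3-methylcyclohex-2-en-1-one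
Product: 22 (3S,4S)-4-[(tert-butyldimethylsilyl)oxy]-3-[2-(1,3-dioxan-2-yl)ethyl]-3-methyl-2-methylidenecyclohexan-1-one, via bromomagnesium enolate 19 (not isolated), via Mannich base 20 (not isolated), via ammonium iodide 21 (not isolated)
Conditions: [2-(1,3-dioxan-2-yl)ethyl]MgBr (2.0 equiv), CuBr·SMe2 (0.3 equiv), THF/Me2S, −78 → −30 °C; then CH2=NMe2+ I−, −78 → 23 °C; then MeI, CH2Cl2, 23 °C; then DBU, 23 °C
Reagents that add atoms: [2-(1,3-dioxan-2-yl)ethyl]magnesium bromide, Br[Mg]CCC1OCCCO1; N,N-dimethylmethyleneiminium iodide, C=[N+](C)C.[I-]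
Why: Copper-mediated 1,4-addition of the acetal Grignard reagent anti to the neighbouring silyloxy group sets the quaternary centre (3S), the enolate is aminomethylated (Mannich reaction with the iminium salt), and Hofmann-type elimination of the quaternised amine gives the α-methylene ketone.

**Step 12**
Reactants: 12 2-[(1S,3aS,5R,8aS)-1-hydroxy-1,4,4,6-tetramethyl-1,2,3,3a,4,5,8,8a-octahydroazulen-5-yl]acetic acid; 22 (3S,4S)-4-[(tert-butyldimethylsilyl)oxy]-3-[2-(1,3-dioxan-2-yl)ethyl]-3-methyl-2-methylidenecyclohexan-1-one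
Product: 23 (2S,3S,4S)-4-[(tert-butyldimethylsilyl)oxy]-3-[2-(1,3-dioxan-2-yl)ethyl]-2-{2-[(1S,3aS,5R,8aS)-1-hydroxy-1,4,4,6-tetramethyl-1,2,3,3a,4,5,8,8a-octahydroazulen-5-yl]ethyl}-3-methylcyclohexan-1-one
Conditions: 12 (1.0 equiv), 22 (1.5 equiv), 9-(2-chlorophenyl)acridine (10 mol %), CH2Cl2, 400 nm LED, 23 °C; then DBU (0.3 equiv), 23 °C
Reagents that add atoms: none
Why: Decarboxylative Giese addition under acridine photocatalysis: the primary radical from the acid adds to the unhindered methylene terminus of the enone, and base equilibration places the new side chain equatorial (2S), cis to the axial angular methyl group.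

**Step 13**
Reactants: 23 (2S,3S,4S)-4-[(tert-butyldimethylsilyl)oxy]-3-[2-(1,3-dioxan-2-yl)ethyl]-2-{2-[(1S,3aS,5R,8aS)-1-hydroxy-1,4,4,6-tetramethyl-1,2,3,3a,4,5,8,8a-octahydroazulen-5-yl]ethyl}-3-methylcyclohexan-1-one
Product: 24 (1R,2S,3S,4S)-4-[(tert-butyldimethylsilyl)oxy]-3-[2-(1,3-dioxan-2-yl)ethyl]-2-{2-[(1S,3aS,5R,8aS)-1-hydroxy-1,4,4,6-tetramethyl-1,2,3,3a,4,5,8,8a-octahydroazulen-5-yl]ethyl}-1,3-dimethylcyclohexan-1-ol
Conditions: MeLi (4 equiv), CeCl3 (4 equiv, dried), THF, −78 °C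
Reagents that add atoms: methyllithium, [Li]C
Why: Organocerium 1,2-addition to an enolisable hindered ketone: the axial angular methyl group blocks axial approach, so the methyl enters equatorially and the new tertiary hydroxyl is axial (1R), cis to the angular methyl.

**Step 14**
Reactants: 24 (1R,2S,3S,4S)-4-[(tert-butyldimethylsilyl)oxy]-3-[2-(1,3-dioxan-2-yl)ethyl]-2-{2-[(1S,3aS,5R,8aS)-1-hydroxy-1,4,4,6-tetramethyl-1,2,3,3a,4,5,8,8a-octahydroazulen-5-yl]ethyl}-1,3-dimethylcyclohexan-1-ol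
Product: 25 (2S,4aS,5S,6R,8aS)-5-{2-[(1S,3aS,5R,8aS)-1-hydroxy-1,4,4,6-tetramethyl-1,2,3,3a,4,5,8,8a-octahydroazulen-5-yl]ethyl}-4a,6-dimethyloctahydro-2H-chromene-2,6-diol (CNP0167351.1)
Conditions: 2 M aq. HCl, THF, 40 °C
Reagents that add atoms: water, O
Why: Acid hydrolysis removes the silyl ether and the dioxane acetal, and the freed equatorial hydroxyl adds to the aldehyde (lactolisation, C–O ring closure) to give the trans-fused pyran with the hydroxyl of the drawn anomer equatorial.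

**Compound list**
1 | 2,4,4-trimethylcyclohex-2-en-1-one | CC1=CC(C)(C)CCC1=O | starting material
2 | 2,4,4-trimethylcyclohexa-2,5-dien-1-one | CC1=CC(C)(C)C=CC1=O | intermediate
3 | bromomagnesium (3S)-3-(but-3-en-1-yl)-4,4,6-trimethylcyclohexa-1,5-dien-1-olate | CC1=CC(C)(C)[C@@H](CCC=C)C=C1O[Mg]Br | intermediate
4 | {[(3S)-3-(but-3-en-1-yl)-4,4,6-trimethylcyclohexa-1,5-dien-1-yl]oxy}trimethylsilane | CC1=CC(C)(C)[C@@H](CCC=C)C=C1O[Si](C)(C)C | intermediate
5 | {[(5S)-5-(but-3-en-1-yl)-2,4,4-trimethylbicyclo[4.1.0]hept-2-en-1-yl]oxy}trimethylsilane, cyclopropane CH2 anti to the butenyl group | CC1=CC(C)(C)[C@@H](CCC=C)[C@@H]2C[C@]12O[Si](C)(C)C | intermediate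
6 | (5R)-5-(but-3-en-1-yl)-6-chloro-2,4,4-trimethylcyclohept-2-en-1-one, both C6 epimers | CC1=CC(C)(C)[C@@H](CCC=C)C(Cl)CC1=O | intermediate
7 | (5S)-5-(but-3-en-1-yl)-2,4,4-trimethylcyclohepta-2,6-dien-1-one | CC1=CC(C)(C)[C@@H](CCC=C)C=CC1=O | intermediate
8 | (5S)-2,4,4-trimethyl-5-(3-oxobutyl)cyclohepta-2,6-dien-1-one | CC1=CC(C)(C)[C@@H](CCC(C)=O)C=CC1=O | intermediate
9 | (1S,3aS,8aS)-1-hydroxy-1,4,4,6-tetramethyl-2,3,3a,4,8,8a-hexahydroazulen-7(1H)-one, cis-fused, OH syn to the ring-fusion hydrogens | O=C1C[C@H]2[C@H](CC[C@]2(C)O)C(C)(C)C=C1C | intermediate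
10 | (1S,3aS,7R,8aS)-1,4,4,6-tetramethyl-1,2,3,3a,4,7,8,8a-octahydroazulene-1,7-diol | O[C@@H]1C[C@H]2[C@H](CC[C@]2(C)O)C(C)(C)C=C1C | intermediate
11 | ethyl 2-[(1S,3aS,5R,8aS)-1-hydroxy-1,4,4,6-tetramethyl-1,2,3,3a,4,5,8,8a-octahydroazulen-5-yl]acetate | CC1=CC[C@H]2[C@H](CC[C@]2(C)O)C(C)(C)[C@@H]1CC(=O)OCC | intermediate
12 | 2-[(1S,3aS,5R,8aS)-1-hydroxy-1,4,4,6-tetramethyl-1,2,3,3a,4,5,8,8a-octahydroazulen-5-yl]acetic acid | CC1=CC[C@H]2[C@H](CC[C@]2(C)O)C(C)(C)[C@@H]1CC(=O)O | intermediate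
13 | 3-methylcyclohex-2-en-1-one | CC1=CC(=O)CCC1 | starting material
14 | bromomagnesium 3-methylcyclohexa-1,3-dien-1-olate | CC1=CCCC(O[Mg]Br)=C1 | intermediate
15 | tert-butyldimethyl[(3-methylcyclohexa-1,3-dien-1-yl)oxy]silane | CC1=CCCC(O[Si](C)(C)C(C)(C)C)=C1 | intermediate
16 | tert-butyldimethyl{[(1R,6S)-1-methyl-7-oxabicyclo[4.1.0]hept-2-en-3-yl]oxy}silane | C[C@]12O[C@H]1CCC(O[Si](C)(C)C(C)(C)C)=C2 | intermediate
17 | (4S)-4-hydroxy-3-methylcyclohex-2-en-1-one | O[C@H]1CCC(=O)C=C1C | intermediate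
18 | (4S)-4-[(tert-butyldimethylsilyl)oxy]-3-methylcyclohex-2-en-1-one | C[Si](C)(C(C)(C)C)O[C@H]1CCC(=O)C=C1C | intermediate
19 | bromomagnesium (3S,4S)-4-[(tert-butyldimethylsilyl)oxy]-3-[2-(1,3-dioxan-2-yl)ethyl]-3-methylcyclohex-1-en-1-olate | Br[Mg]OC1=C[C@](C)(CCC2OCCCO2)[C@@H](O[Si](C)(C)C(C)(C)C)CC1 | intermediate
20 | (3S,4S)-4-[(tert-butyldimethylsilyl)oxy]-2-[(dimethylamino)methyl]-3-[2-(1,3-dioxan-2-yl)ethyl]-3-methylcyclohexan-1-one, both C2 epimers | CN(C)CC1[C@](C)(CCC2OCCCO2)[C@@H](O[Si](C)(C)C(C)(C)C)CCC1=O | intermediate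
21 | {(2S,3S)-3-[(tert-butyldimethylsilyl)oxy]-2-[2-(1,3-dioxan-2-yl)ethyl]-2-methyl-6-oxocyclohexyl}methyl(trimethyl)ammonium iodide, both C1 epimers | C[N+](C)(C)CC1[C@](C)(CCC2OCCCO2)[C@@H](O[Si](C)(C)C(C)(C)C)CCC1=O.[I-] | intermediate
22 | (3S,4S)-4-[(tert-butyldimethylsilyl)oxy]-3-[2-(1,3-dioxan-2-yl)ethyl]-3-methyl-2-methylidenecyclohexan-1-one | C=C1[C@](C)(CCC2OCCCO2)[C@@H](O[Si](C)(C)C(C)(C)C)CCC1=O | intermediate
23 | (2S,3S,4S)-4-[(tert-butyldimethylsilyl)oxy]-3-[2-(1,3-dioxan-2-yl)ethyl]-2-{2-[(1S,3aS,5R,8aS)-1-hydroxy-1,4,4,6-tetramethyl-1,2,3,3a,4,5,8,8a-octahydroazulen-5-yl]ethyl}-3-methylcyclohexan-1-one | CC1=CC[C@H]2[C@H](CC[C@]2(C)O)C(C)(C)[C@@H]1CC[C@H]1[C@](C)(CCC2OCCCO2)[C@@H](O[Si](C)(C)C(C)(C)C)CCC1=O | intermediate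
24 | (1R,2S,3S,4S)-4-[(tert-butyldimethylsilyl)oxy]-3-[2-(1,3-dioxan-2-yl)ethyl]-2-{2-[(1S,3aS,5R,8aS)-1-hydroxy-1,4,4,6-tetramethyl-1,2,3,3a,4,5,8,8a-octahydroazulen-5-yl]ethyl}-1,3-dimethylcyclohexan-1-ol | CC1=CC[C@H]2[C@H](CC[C@]2(C)O)C(C)(C)[C@@H]1CC[C@H]1[C@](C)(CCC2OCCCO2)[C@@H](O[Si](C)(C)C(C)(C)C)CC[C@@]1(C)O | intermediate
25 | (2S,4aS,5S,6R,8aS)-5-{2-[(1S,3aS,5R,8aS)-1-hydroxy-1,4,4,6-tetramethyl-1,2,3,3a,4,5,8,8a-octahydroazulen-5-yl]ethyl}-4a,6-dimethyloctahydro-2H-chromene-2,6-diol (CNP0167351.1) | CC1=CC[C@H]2[C@H](CC[C@]2(C)O)C(C)(C)[C@@H]1CC[C@H]1[C@]2(C)CC[C@@H](O)O[C@H]2CC[C@@]1(C)O | target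

**Step count**
Total: 14 steps. Longest linear sequence: 10 steps (steps 1–7, then 12–14); the right-hand branch is steps 8–11.

**Three steps most likely to fail**

Step 9 (the proposed new step). The risks are epoxidation at the enol ether double bond instead of the distal one, and a low or reversed enantioselectivity for this cyclic diene. The fallback uses known chemistry, sets out from 15 and comes back at 17. Compound 15 is oxidised with mCPBA/NaHCO3 in CH2Cl2 at −20 °C (racemic vinylogous Rubottom oxidation) and hydrolysed to racemic 4-hydroxy-3-methylcyclohex-2-en-1-one F1. F1 is resolved with Burkholderia cepacia lipase and vinyl acetate in t-BuOMe, which acetylates the R enantiomer to (1R)-2-methyl-4-oxocyclohex-2-en-1-yl acetate F2 and leaves the S alcohol. Chromatography then delivers 17.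

Step 5. SmI2 may simply reduce the cross-conjugated dienone, over-reduce enone 9, or give the other carbinol epimer. The fallback sets out from 8 and comes back at 9. Kinetic enolisation of the methyl ketone with LiN(i-Pr)2 at −78 °C and silylation with t-BuMe2SiCl/HMPA gives the terminal silyl enol ether (5S)-5-{3-[(tert-butyldimethylsilyl)oxy]but-3-en-1-yl}-2,4,4-trimethylcyclohepta-2,6-dien-1-one F3. Fe(acac)3 (cat.) and PhSiH3 in EtOH/ethylene glycol at 60 °C then start a hydrogen-atom-transfer radical conjugate addition: the α-silyloxy tertiary radical closes 5-exo onto the dienone to give the silyl ether (1S,3aS,8aS)-1-[(tert-butyldimethylsilyl)oxy]-1,4,4,6-tetramethyl-2,3,3a,4,8,8a-hexahydroazulen-7(1H)-one F4. Bu4NF removes the silyl group and gives 9.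

Step 12. The primary radical is homoallylic and could rearrange (3-exo closure and vinyl shift) before it is trapped, and the α-methylene ketone may dimerise. The fallback is a polar union that sets out from 10 and 18 and comes back at 23. The Johnson–Claisen ester 11 is isolated and reduced with i-Bu2AlH at −78 °C to the aldehyde 2-[(1S,3aS,5R,8aS)-1-hydroxy-1,4,4,6-tetramethyl-1,2,3,3a,4,5,8,8a-octahydroazulen-5-yl]acetaldehyde F5. Enolate 19, generated from 18 as in step 11, is trapped with F5 at −78 °C to give the aldol adduct F6 (mixture at the two new centres). MsCl/Et3N followed by DBU dehydrates it to the alkylidene ketone F7 (E/Z mixture). Conjugate reduction with [(Ph3P)CuH]6 and DBU equilibration of the α-centre then give 23.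

**Further compounds**
F1 | step 9 | racemic 4-hydroxy-3-methylcyclohex-2-en-1-one | CC1=CC(=O)CCC1O
F2 | step 9 | (1R)-2-methyl-4-oxocyclohex-2-en-1-yl acetate | CC(=O)O[C@@H]1CCC(=O)C=C1C
F3 | step 5 | (5S)-5-{3-[(tert-butyldimethylsilyl)oxy]but-3-en-1-yl}-2,4,4-trimethylcyclohepta-2,6-dien-1-one | CC1=CC(C)(C)[C@@H](CCC(=C)O[Si](C)(C)C(C)(C)C)C=CC1=O
F4 | step 5 | (1S,3aS,8aS)-1-[(tert-butyldimethylsilyl)oxy]-1,4,4,6-tetramethyl-2,3,3a,4,8,8a-hexahydroazulen-7(1H)-one | O=C1C[C@H]2[C@H](CC[C@]2(C)O[Si](C)(C)C(C)(C)C)C(C)(C)C=C1C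
F5 | step 12 | 2-[(1S,3aS,5R,8aS)-1-hydroxy-1,4,4,6-tetramethyl-1,2,3,3a,4,5,8,8a-octahydroazulen-5-yl]acetaldehyde | CC1=CC[C@H]2[C@H](CC[C@]2(C)O)C(C)(C)[C@@H]1CC=O
F6 | step 12 | (3S,4S)-4-[(tert-butyldimethylsilyl)oxy]-3-[2-(1,3-dioxan-2-yl)ethyl]-2-{1-hydroxy-2-[(1S,3aS,5R,8aS)-1-hydroxy-1,4,4,6-tetramethyl-1,2,3,3a,4,5,8,8a-octahydroazulen-5-yl]ethyl}-3-methylcyclohexan-1-one, mixture at the carbinol and at C2 | CC1=CC[C@H]2[C@H](CC[C@]2(C)O)C(C)(C)[C@@H]1CC(O)C1[C@](C)(CCC2OCCCO2)[C@@H](O[Si](C)(C)C(C)(C)C)CCC1=O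
F7 | step 12 | (3S,4S)-4-[(tert-butyldimethylsilyl)oxy]-3-[2-(1,3-dioxan-2-yl)ethyl]-2-{2-[(1S,3aS,5R,8aS)-1-hydroxy-1,4,4,6-tetramethyl-1,2,3,3a,4,5,8,8a-octahydroazulen-5-yl]ethylidene}-3-methylcyclohexan-1-one, E/Z mixture | CC1=CC[C@H]2[C@H](CC[C@]2(C)O)C(C)(C)[C@@H]1CC=C1[C@](C)(CCC2OCCCO2)[C@@H](O[Si](C)(C)C(C)(C)C)CCC1=O
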